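## Structural features

Agrimol F (22) is an achiral trimeric acylphloroglucinol. A central 2,4,6-trihydroxybutyrophenone (ring B: butanoyl on B1, hydroxyls on B2, B4 and B6) is joined at B3 and B5 through two CH2 bridges to two outer rings, ring A (acetyl) and ring C (butanoyl). Each outer ring is a fully substituted C-methylphloroglucinol ketone: bridge on carbon 1, OH on 2, CH3 on 3, OCH3 on 4, acyl on 5, OH on 6. There is no stereocentre, so every difficulty is one of constitution. All three rings are electron-rich polyphenols that oxidise easily as phenolates, and CH2 bridges between phloroglucinol-type rings can change partners in hot base or strong acid. Two problems dominate: the methyl ether must sit on one particular oxygen out of three on each outer ring (the one between acyl and C-methyl), and two different outer rings must be attached to the two equivalent free carbons of ring B. The plan uses the position of A6–OH and C6–OH ortho to the aryl ketones. Without them each outer ring is a 2,4-dihydroxy-3-methylphenyl ketone with one carbonyl-chelated and one free hydroxyl, so the ether position and the single activated ring carbon are defined without choice. In the assembled trimer A6–H and C6–H are then the only aryl hydrogens, each next to a ketone that can guide a metal to it.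

## Logic of the disconnections

**22 ⇒ 21.** The five ester C–O bonds (three on ring B, one each on A2 and C2) are cut. Keeping the polyphenol acylated until the last step protects it from oxidation and leaves only one mild operation after the key step. The forward step must remove five aryl acetates without base-induced bridge exchange or air oxidation.

**21 ⇒ 19 (through 20).** The A6–O and C6–O bonds are cut. This takes away the one oxygen on each outer ring that made the methyl ether position and the bridging site ambiguous. The forward step must oxygenate two congested aryl C–H bonds, each flanked by a ketone and a benzylic carbon, and spare the diarylmethane CH2 groups, the ketone side chains and the arene rings. Acetates are retained as masking groups because they are the smallest esters that tolerate CF3CO2H, add least to the crowding around A6 and C6, and leave together. The one refinement of the precursor stage is (CF3CO)2O in the medium, so that each new oxygen stays as an electron-poor ester until work-up. The constitutions of 19 and 21 were checked atom by atom against 22 and need no correction.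

**19 ⇒ 18.** Five O–acetyl bonds are cut. The forward step must be exhaustive, since any free phenol left in 19 would be oxidised by the iodine reagent.

**18 ⇒ 16 + 14 (through 17).** The bond between B5 and its CH2 is cut, with the CH2 staying on ring C as an aminomethyl group. After the first bridge only one nucleophilic carbon remains on ring B, and ring C carries its electrophilic carbon at its only activated position, so the constitution is fixed. The forward step must be mild enough that the first bridge does not exchange.

**16 ⇒ 8 + 5 (through 15).** The B3–CH2 bond is cut in the same way. Ring B has two equivalent free carbons, so the forward step needs an excess of 8 to stop at monoalkylation.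

**14 ⇒ 13 and 5 ⇒ 4.** The aryl C–CH2N bond is cut (Mannich retron). Only the carbon ortho to the free OH and para to OCH3 is activated, so the forward step has a single possible site.

**13 ⇒ 12 ⇒ 11 ⇒ 10 and 4 ⇒ 3 ⇒ 2 ⇒ 1.** The O–benzyl and O–methyl bonds are cut. The free hydroxyl is benzylated first, the chelated one is then methylated, and the benzyl group is removed. The forward steps rely on the large reactivity gap between the chelated and the free hydroxyl.

**10 ⇒ 9 + 7 and 8 ⇒ 6 + 7.** The aryl–acyl bonds are cut (Friedel–Crafts retron). The ring positions in 9 and in 6 are equivalent, and the first acyl group deactivates the ring against a second.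

## Other disconnections considered

**Alternative 1:** The cut runs through ring B (B3–B4, B4–B5 and B1–B6). Ring B is built from a four-carbon cyclobutenone A1 carrying the ring A arm and a two-carbon siloxyalkyne A2 carrying the ring C arm.
- **Forward key step:** heating A1 with A2 should open the cyclobutenone to a vinylketene, which adds to the ynol ether in a [2+2] sense. A second four-electron ring opening, a six-electron electrocyclisation and tautomerisation would give phenol A3 (B4 free, B2 benzyl ether, B6 silyl ether).
- **In favour:** the two different arms are fixed on B3 and B5 by the connectivity of the partners, so neither statistical bridging nor bridge exchange can occur. On this point the alternative is better than the chosen plan. The pericyclic cascade is also a well-established reaction type, which is better precedent than a new C–H oxygenation.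
- **Against:** A3 still lacks both butanoyl groups (B1 and C5 unsubstituted). Two Friedel–Crafts acylations would have to follow on rings laden with benzyl ethers that Lewis acids tend to cleave, then desilylation and hydrogenolysis. A1 and A2 each need long sequences, and their fully oxygenated arms bring back the problem of placing one methyl ether among three oxygens. The annulation must also form a pentasubstituted phenol between two bulky benzylic groups.
- **Comparison:** structurally cleaner in arm placement and mechanistically on firmer ground, but far behind in step economy: the two partners alone would likely exceed the whole chosen route, and several steps would follow the key step instead of one.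

**Alternative 2:** The cut removes the C6–O bond and the C5–acyl bond of ring C, leading back to an aryne precursor A4 and butanoic acid 7.
- **Forward key step:** fluoride (CsF) would release the aryne from A4. The carboxylate oxygen should add to the aryne carbon remote from the methoxy group, and the resulting aryl anion next to OCH3 should take the acyl group through a four-membered transition state, giving the ortho-hydroxy ketone A5.
- **In favour:** acyl and hydroxyl are placed side by side in one operation, with regiochemistry set by the inductive effect of the methoxy group. The reaction type is known, so on precedent it is better than the chosen key step. It would also give a fully oxygenated ring C, so no oxidation on the trimer is needed; debenzylation of A5 would give the same phenol as F8.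
- **Against:** it solves only ring C, and ring A would need a second run with acetic acid. A4 is a pentasubstituted benzene in which three oxygens of a methylphloroglucinol are already differentiated (triflate, methyl ether, benzyl ether), so the placement problem is moved upstream rather than removed. Simple O-arylation to the aryl ester competes with acyl transfer. The trimer assembly is left untouched.
- **Comparison:** equal to the chosen plan in that both leave the bridging to Mannich-type chemistry; better in precedent for the key bond formation; worse in structure logic and step economy, because the chosen plan takes the ether position from a cheap resorcinol ketone in three routine steps.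

**Alternative 3:** The cut removes A2–A3, A4–A5, C2–C3 and C4–C5. Rings A and C each arise from a 2-pyranone of the bis(pyranone) A6 and one molecule of 1-methoxyprop-1-yne A7.
- **Forward key step:** heating A6 with excess A7 should give two [4+2] additions across pyranone carbons 3 and 6, each followed by a decarboxylative retro-cycloaddition, delivering the hepta-benzyl ether A8. The methyl-bearing, nucleophilic carbon of A7 should bond to pyranone carbon 6 and the methoxy-bearing carbon to the acyl-bearing carbon 3.
- **In favour:** both outer rings form at once with every oxygen and both C-methyl and methoxy groups in place. Only one global hydrogenolysis would follow, so it is the equal of the chosen plan in steps after the key step. It is also more convergent at the end.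
- **Against:** A6 is an extremely elaborate substrate. Each pyranone must carry an acyl group, two benzyloxy groups and the bridge, and a 6-benzyloxy-2-pyranone is a masked glutaconic anhydride that is hydrolytically fragile and has no short synthesis. The cycloaddition must join fully substituted diene termini to give hexasubstituted benzenes, twice. The regiochemistry rests on a polarisation that the two donor benzyloxy groups blur. A7 is volatile and sensitive.
- **Comparison:** structurally the most direct, since the key step product is the complete skeleton; mechanistically a known reaction type but far outside its usual substitution range; equal after the key step; much worse before it.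

Key step: step 14

Assumption: rings A and C are numbered from the CH2-bearing carbon (1) through OH (2), CH3 (3), OCH3 (4) and acyl (5) to carbon 6, and ring B from the butanoyl-bearing carbon (1). The target has no stereocentre, so no SMILES needs stereodescriptors; A1 is racemic.

## Route

Step 1
Reactants: 1 1-(2,4-dihydroxy-3-methylphenyl)ethanone
Product: 2 1-[4-(benzyloxy)-2-hydroxy-3-methylphenyl]ethanone
Conditions: BnBr (1.05 equiv), K2CO3, acetone, reflux
Reagents that add atoms: benzyl bromide, BrCc1ccccc1
Why: Williamson etherification; the 2-OH is hydrogen-bonded to the ketone and flanked by acyl and methyl, so the weak base should alkylate only the free 4-OH.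

Step 2
Reactants: 2 1-[4-(benzyloxy)-2-hydroxy-3-methylphenyl]ethanone
Product: 3 1-[4-(benzyloxy)-2-methoxy-3-methylphenyl]ethanone
Conditions: MeI (excess), K2CO3, DMF, 60 °C
Reagents that add atoms: iodomethane, CI
Why: O-methylation of the chelated phenol under forcing Williamson conditions; it is the only hydroxyl left, so the ether position is fixed.

Step 3
Reactants: 3 1-[4-(benzyloxy)-2-methoxy-3-methylphenyl]ethanone
Product: 4 1-(4-hydroxy-2-methoxy-3-methylphenyl)ethanone
Conditions: H2 (1 atm), 10% Pd/C, EtOAc, rt
Reagents that add atoms: none
Why: Hydrogenolysis of the benzyl ether; in a neutral solvent at ambient pressure the aryl ketone should survive if the reaction is stopped after one equivalent of hydrogen.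

Step 4
Reactants: 4 1-(4-hydroxy-2-methoxy-3-methylphenyl)ethanone
Product: 5 1-{5-[(dimethylamino)methyl]-4-hydroxy-2-methoxy-3-methylphenyl}ethanone
Conditions: 40% aq. Me2NH, 37% aq. CH2O, EtOH, reflux
Reagents that add atoms: formaldehyde, C=O; dimethylamine, CNC
Why: Phenol Mannich reaction; the carbon ortho to the free OH and para to OCH3 is the only activated ring position, and the other aryl C–H is ortho to the ketone and inert.

Step 5
Reactants: 6 phloroglucinol; 7 butanoic acid
Product: 8 1-(2,4,6-trihydroxyphenyl)butan-1-one
Conditions: BF3·OEt2 (as solvent), 90 °C; aq. work-up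
Reagents that add atoms: none
Why: Friedel–Crafts C-acylation of a phenol with a carboxylic acid (Nencki type); the three ring carbons are equivalent and the first acyl group deactivates the ring against a second.

Step 6
Reactants: 9 2-methylresorcinol; 7 butanoic acid
Product: 10 1-(2,4-dihydroxy-3-methylphenyl)butan-1-one
Conditions: BF3·OEt2 (as solvent), 90 °C; aq. work-up
Reagents that add atoms: none
Why: Friedel–Crafts acylation at the position ortho to one OH and para to the other; the two such positions are equivalent and the carbon meta to both hydroxyls is unreactive.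

Step 7
Reactants: 10 1-(2,4-dihydroxy-3-methylphenyl)butan-1-one
Product: 11 1-[4-(benzyloxy)-2-hydroxy-3-methylphenyl]butan-1-one
Conditions: BnBr (1.05 equiv), K2CO3, acetone, reflux
Reagents that add atoms: benzyl bromide, BrCc1ccccc1
Why: Williamson etherification, selective for the non-chelated 4-OH as in step 1.

Step 8
Reactants: 11 1-[4-(benzyloxy)-2-hydroxy-3-methylphenyl]butan-1-one
Product: 12 1-[4-(benzyloxy)-2-methoxy-3-methylphenyl]butan-1-one
Conditions: MeI (excess), K2CO3, DMF, 60 °C
Reagents that add atoms: iodomethane, CI
Why: O-methylation of the remaining chelated phenol as in step 2.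

Step 9
Reactants: 12 1-[4-(benzyloxy)-2-methoxy-3-methylphenyl]butan-1-one
Product: 13 1-(4-hydroxy-2-methoxy-3-methylphenyl)butan-1-one
Conditions: H2 (1 atm), 10% Pd/C, EtOAc, rt
Reagents that add atoms: none
Why: Benzyl ether hydrogenolysis as in step 3.

Step 10
Reactants: 13 1-(4-hydroxy-2-methoxy-3-methylphenyl)butan-1-one
Product: 14 1-{5-[(dimethylamino)methyl]-4-hydroxy-2-methoxy-3-methylphenyl}butan-1-one
Conditions: 40% aq. Me2NH, 37% aq. CH2O, EtOH, reflux
Reagents that add atoms: formaldehyde, C=O; dimethylamine, CNC
Why: Phenol Mannich reaction at the single activated ring carbon as in step 4.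

Step 11
Reactants: 5 1-{5-[(dimethylamino)methyl]-4-hydroxy-2-methoxy-3-methylphenyl}ethanone; 8 1-(2,4,6-trihydroxyphenyl)butan-1-one (3 equiv)
Product: 16 1-{3-[(5-acetyl-2-hydroxy-4-methoxy-3-methylphenyl)methyl]-2,4,6-trihydroxyphenyl}butan-1-one, via ring A ortho-quinone methide 15 (not isolated)
Conditions: 1,4-dioxane, 100 °C, Ar stream
Reagents that add atoms: none
Why: Thermal loss of Me2NH from the phenolic Mannich base should give the ortho-quinone methide, which is trapped by Michael addition of a ring carbon of 8 and rearomatises. The excess of 8 favours monoalkylation, and ring A has no second reactive site, so it cannot oligomerise.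

Step 12
Reactants: 16 1-{3-[(5-acetyl-2-hydroxy-4-methoxy-3-methylphenyl)methyl]-2,4,6-trihydroxyphenyl}butan-1-one; 14 1-{5-[(dimethylamino)methyl]-4-hydroxy-2-methoxy-3-methylphenyl}butan-1-one (1.2 equiv)
Product: 18 1-{3-[(5-acetyl-2-hydroxy-4-methoxy-3-methylphenyl)methyl]-5-[(5-butanoyl-2-hydroxy-4-methoxy-3-methylphenyl)methyl]-2,4,6-trihydroxyphenyl}butan-1-one, via ring C ortho-quinone methide 17 (not isolated)
Conditions: 1,4-dioxane, 100 °C, Ar stream
Reagents that add atoms: none
Why: Same ortho-quinone methide Michael addition; 16 has only one nucleophilic ring carbon left (B5), so the second, different arm can enter at one place only.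

Step 13
Reactants: 18 1-{3-[(5-acetyl-2-hydroxy-4-methoxy-3-methylphenyl)methyl]-5-[(5-butanoyl-2-hydroxy-4-methoxy-3-methylphenyl)methyl]-2,4,6-trihydroxyphenyl}butan-1-one
Product: 19 2-butanoyl-4-[(2-acetoxy-5-acetyl-4-methoxy-3-methylphenyl)methyl]-6-[(2-acetoxy-5-butanoyl-4-methoxy-3-methylphenyl)methyl]benzene-1,3,5-triyl triacetate
Conditions: Ac2O (excess), pyridine, DMAP (cat.), 50 °C
Reagents that add atoms: acetic anhydride, CC(=O)OC(C)=O
Why: Nucleophile-catalysed O-acetylation of all five phenols; every ring carbon of 18 is substituted except A6 and C6, which are not nucleophilic, so only O-acylation is possible.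

Step 14
Reactants: 19 2-butanoyl-4-[(2-acetoxy-5-acetyl-4-methoxy-3-methylphenyl)methyl]-6-[(2-acetoxy-5-butanoyl-4-methoxy-3-methylphenyl)methyl]benzene-1,3,5-triyl triacetate
Product: 21 2-butanoyl-4-[(2-acetoxy-5-acetyl-6-hydroxy-4-methoxy-3-methylphenyl)methyl]-6-[(2-acetoxy-5-butanoyl-6-hydroxy-4-methoxy-3-methylphenyl)methyl]benzene-1,3,5-triyl triacetate, via bis(trifluoroacetate) 20 (not isolated)
Conditions: [RuCl2(p-cymene)]2 (10 mol %), PhI(OCOCF3)2 (3 equiv), CF3CO2H/(CF3CO)2O, 80 °C; then H2O, rt
Reagents that add atoms: [bis(trifluoroacetoxy)iodo]benzene, O=C(O[I](OC(=O)C(F)(F)F)c1ccccc1)C(F)(F)F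
Why: Proposed new method: each outer ketone oxygen should bind a cationic divalent ruthenium trifluoroacetate species, and carboxylate-assisted deprotonation of the only ortho hydrogen (A6–H, then C6–H) should give a five-membered ruthenacycle. PhI(OCOCF3)2 should oxidise this to a tetravalent ruthenium aryl, from which C–O reductive elimination delivers the aryl trifluoroacetate and returns divalent ruthenium; the two trifluoroacetates of 20 are hydrolysed on aqueous work-up while the five aryl acetates remain. The closest known reaction type is ketone-directed ortho C–H oxygenation of simple aryl ketones with divalent ruthenium or divalent palladium catalysts and trivalent iodine oxidants; new here is its twofold use on C–H bonds flanked by the ketone and a benzylic substituent in a peracylated polyphenol. No ring is closed and no stereocentre is formed. The selectivity needed is for the two aryl C–H bonds over the diarylmethane CH2 groups, the ketone alpha-positions and the arene pi-systems. A6–H and C6–H are the only aryl hydrogens and the only C–H bonds that can reach the metal through a five-membered chelate, the ring B ketone has no ortho hydrogen, and the acetates lower the electron density of all three rings so that outer-sphere oxidation by the iodine reagent is disfavoured. (CF3CO)2O keeps the medium dry and holds each new oxygen as an electron-poor ester, which should prevent further oxidation to quinones.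

Step 15
Reactants: 21 2-butanoyl-4-[(2-acetoxy-5-acetyl-6-hydroxy-4-methoxy-3-methylphenyl)methyl]-6-[(2-acetoxy-5-butanoyl-6-hydroxy-4-methoxy-3-methylphenyl)methyl]benzene-1,3,5-triyl triacetate
Product: 22 Agrimol F, 1-{3-[(3-acetyl-2,6-dihydroxy-4-methoxy-5-methylphenyl)methyl]-5-[(3-butanoyl-2,6-dihydroxy-4-methoxy-5-methylphenyl)methyl]-2,4,6-trihydroxyphenyl}butan-1-one
Conditions: K2CO3, MeOH (degassed), Ar, 0 °C to rt; then 1 M HCl
Reagents that add atoms: none
Why: Base-mediated transesterification of the five aryl acetates to methyl acetate; low temperature, exclusion of air and an acidic quench limit phenolate oxidation and bridge exchange.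

## Compound list

1 | 1-(2,4-dihydroxy-3-methylphenyl)ethanone | CC(=O)c1ccc(O)c(C)c1O | starting material
2 | 1-[4-(benzyloxy)-2-hydroxy-3-methylphenyl]ethanone | CC(=O)c1ccc(OCc2ccccc2)c(C)c1O | intermediate
3 | 1-[4-(benzyloxy)-2-methoxy-3-methylphenyl]ethanone | CC(=O)c1ccc(OCc2ccccc2)c(C)c1OC | intermediate
4 | 1-(4-hydroxy-2-methoxy-3-methylphenyl)ethanone | CC(=O)c1ccc(O)c(C)c1OC | intermediate
5 | 1-{5-[(dimethylamino)methyl]-4-hydroxy-2-methoxy-3-methylphenyl}ethanone | CC(=O)c1cc(CN(C)C)c(O)c(C)c1OC | intermediate
6 | phloroglucinol (benzene-1,3,5-triol) | Oc1cc(O)cc(O)c1 | starting material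
7 | butanoic acid | CCCC(=O)O | starting material
8 | 1-(2,4,6-trihydroxyphenyl)butan-1-one | CCCC(=O)c1c(O)cc(O)cc1O | intermediate
9 | 2-methylresorcinol (2-methylbenzene-1,3-diol) | Cc1c(O)cccc1O | starting material
10 | 1-(2,4-dihydroxy-3-methylphenyl)butan-1-one | CCCC(=O)c1ccc(O)c(C)c1O | intermediate
11 | 1-[4-(benzyloxy)-2-hydroxy-3-methylphenyl]butan-1-one | CCCC(=O)c1ccc(OCc2ccccc2)c(C)c1O | intermediate
12 | 1-[4-(benzyloxy)-2-methoxy-3-methylphenyl]butan-1-one | CCCC(=O)c1ccc(OCc2ccccc2)c(C)c1OC | intermediate
13 | 1-(4-hydroxy-2-methoxy-3-methylphenyl)butan-1-one | CCCC(=O)c1ccc(O)c(C)c1OC | intermediate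
14 | 1-{5-[(dimethylamino)methyl]-4-hydroxy-2-methoxy-3-methylphenyl}butan-1-one | CCCC(=O)c1cc(CN(C)C)c(O)c(C)c1OC | intermediate
15 | ring A ortho-quinone methide, 4-acetyl-3-methoxy-2-methyl-6-methylidenecyclohexa-2,4-dien-1-one (formed in the flask, not isolated) | C=C1C=C(C(C)=O)C(OC)=C(C)C1=O | intermediate
16 | 1-{3-[(5-acetyl-2-hydroxy-4-methoxy-3-methylphenyl)methyl]-2,4,6-trihydroxyphenyl}butan-1-one | CCCC(=O)c1c(O)cc(O)c(Cc2cc(C(C)=O)c(OC)c(C)c2O)c1O | intermediate
17 | ring C ortho-quinone methide, 4-butanoyl-3-methoxy-2-methyl-6-methylidenecyclohexa-2,4-dien-1-one (formed in the flask, not isolated) | C=C1C=C(C(=O)CCC)C(OC)=C(C)C1=O | intermediate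
18 | 1-{3-[(5-acetyl-2-hydroxy-4-methoxy-3-methylphenyl)methyl]-5-[(5-butanoyl-2-hydroxy-4-methoxy-3-methylphenyl)methyl]-2,4,6-trihydroxyphenyl}butan-1-one | CCCC(=O)c1c(O)c(Cc2cc(C(C)=O)c(OC)c(C)c2O)c(O)c(Cc2cc(C(=O)CCC)c(OC)c(C)c2O)c1O | intermediate
19 | penta-acetate of 18, 2-butanoyl-4-[(2-acetoxy-5-acetyl-4-methoxy-3-methylphenyl)methyl]-6-[(2-acetoxy-5-butanoyl-4-methoxy-3-methylphenyl)methyl]benzene-1,3,5-triyl triacetate | CCCC(=O)c1c(OC(C)=O)c(Cc2cc(C(C)=O)c(OC)c(C)c2OC(C)=O)c(OC(C)=O)c(Cc2cc(C(=O)CCC)c(OC)c(C)c2OC(C)=O)c1OC(C)=O | intermediate
20 | penta-acetate 19 carrying trifluoroacetoxy groups on A6 and C6 (formed in the flask, not isolated) | CCCC(=O)c1c(OC(C)=O)c(Cc2c(OC(=O)C(F)(F)F)c(C(C)=O)c(OC)c(C)c2OC(C)=O)c(OC(C)=O)c(Cc2c(OC(=O)C(F)(F)F)c(C(=O)CCC)c(OC)c(C)c2OC(C)=O)c1OC(C)=O | intermediate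
21 | Agrimol F penta-acetate with free hydroxyls on A6 and C6, 2-butanoyl-4-[(2-acetoxy-5-acetyl-6-hydroxy-4-methoxy-3-methylphenyl)methyl]-6-[(2-acetoxy-5-butanoyl-6-hydroxy-4-methoxy-3-methylphenyl)methyl]benzene-1,3,5-triyl triacetate | CCCC(=O)c1c(OC(C)=O)c(Cc2c(O)c(C(C)=O)c(OC)c(C)c2OC(C)=O)c(OC(C)=O)c(Cc2c(O)c(C(=O)CCC)c(OC)c(C)c2OC(C)=O)c1OC(C)=O | intermediate
22 | Agrimol F, 1-{3-[(3-acetyl-2,6-dihydroxy-4-methoxy-5-methylphenyl)methyl]-5-[(3-butanoyl-2,6-dihydroxy-4-methoxy-5-methylphenyl)methyl]-2,4,6-trihydroxyphenyl}butan-1-one | CCCC(=O)c1c(O)c(Cc2c(O)c(C)c(OC)c(C(C)=O)c2O)c(O)c(Cc2c(O)c(C)c(OC)c(C(=O)CCC)c2O)c1O | target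

## Step count and least certain steps

Total step count: 15. Longest linear sequence: 9 steps (steps 6, 7, 8, 9, 10, 12, 13, 14, 15 from 9; the sequence from 1 through steps 1–4, 11–15 is equally long).

**Step 14 (key step, proposed new method).** Most likely to go wrong:
- Cyclometalation at A6–H and C6–H may be too slow, because each bond is wedged between the ketone and a benzylic carbon that carries a peracetylated ring.
- Unguided oxidation by the iodine reagent at the diarylmethane CH2 groups or at the arene rings could then take over.
- The reaction could stop after one of the two oxygenations, or acetate–trifluoroacetate exchange in the acidic medium could expose phenols to the oxidant.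

Fallback (known chemistry): the oxygen is introduced on each outer ketone before bridging, where the ortho C–H bond has a free neighbour and directed hydroxylation of aryl ketones is established. It sets out from 4 and 13 and returns at 22.
- 4 is acetylated (Ac2O, pyridine) to 4-acetyl-3-methoxy-2-methylphenyl acetate F1.
- Ketone-directed ortho-oxygenation of F1 with [RuCl2(p-cymene)]2 and PhI(OCOCF3)2 in CF3CO2H/(CF3CO)2O gives 5-acetoxy-2-acetyl-3-methoxy-4-methylphenyl trifluoroacetate F2 in the flask.
- K2CO3 in methanol on the crude material removes both esters and gives 1-(4,6-dihydroxy-2-methoxy-3-methylphenyl)ethanone F3.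
- A Mannich reaction (Me2NH, CH2O) at the one remaining ring carbon gives 1-{3-[(dimethylamino)methyl]-2,4-dihydroxy-6-methoxy-5-methylphenyl}ethanone F4.
- Heating F4 with excess 8 gives the ring A–ring B dimer 1-{3-[(3-acetyl-2,6-dihydroxy-4-methoxy-5-methylphenyl)methyl]-2,4,6-trihydroxyphenyl}butan-1-one F5.
- In the same way 13 is converted into 4-butanoyl-3-methoxy-2-methylphenyl acetate F6, 5-acetoxy-2-butanoyl-3-methoxy-4-methylphenyl trifluoroacetate F7 (in the flask), 1-(4,6-dihydroxy-2-methoxy-3-methylphenyl)butan-1-one F8 and its Mannich base 1-{3-[(dimethylamino)methyl]-2,4-dihydroxy-6-methoxy-5-methylphenyl}butan-1-one F9.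
- Heating F5 with F9 gives 22 directly.

The price is that F1 and F6 have a second, electronically activated aryl hydrogen, and that fully oxygenated partners are more prone to bridge exchange during coupling.

**Step 12.** Most likely to go wrong: exchange of the first CH2 bridge under the hot, amine-containing conditions (retro-Michael loss of an outer ring and recombination), which would scramble the outer rings into symmetric trimers; capture of the ortho-quinone methide by the hindered last ring B carbon may also be slow.

Fallback (roles of the partners reversed): it sets out from 16 and 13 and returns at 18. A Mannich reaction of 16 (Me2NH, CH2O, EtOH, rt) at B5 gives 1-{3-[(5-acetyl-2-hydroxy-4-methoxy-3-methylphenyl)methyl]-5-[(dimethylamino)methyl]-2,4,6-trihydroxyphenyl}butan-1-one F10. F10 has no free nucleophilic carbon and is heated with excess 13, whose only activated carbon traps the ring B quinone methide to give 18.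

**Step 11.** Most likely to go wrong: alkylation of both free carbons of 8 despite the excess, because the first benzyl group does not deactivate the ring, together with loss of material on separating the monoadduct from recovered 8.

Fallback (acyl group introduced after bridging): it sets out from 5 and 6 and returns at 16. 5 is heated with a large excess of 6 to give 1-{4-hydroxy-2-methoxy-3-methyl-5-[(2,4,6-trihydroxyphenyl)methyl]phenyl}ethanone F11. Friedel–Crafts acylation of F11 with 7 in BF3·OEt2 at one of the two equivalent free carbons of the phloroglucinol ring gives 16; acylation stops after one acyl group, as in step 5.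

**Step 15.** Most likely to go wrong: phenolate-driven exchange of the CH2 bridges and air oxidation of the free polyphenol during basic methanolysis.

Fallback (ester set removable without base): it sets out from 18 and returns at 22.
- 18 is acylated with chloroacetic anhydride and pyridine to the penta(chloroacetate) F12.
- The oxygenation of step 14 applied to F12 gives the A6,C6-bis(trifluoroacetate) F13 in the flask and, after aqueous work-up, the A6,C6-dihydroxy penta(chloroacetate) F14.
- Thiourea with NaHCO3 in ethanol removes the five chloroacetyl groups by S-alkylation and cyclisation onto the ester carbonyl under near-neutral conditions and gives 22.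

## Further compounds

F1 | step 14 | 4-acetyl-3-methoxy-2-methylphenyl acetate | CC(=O)Oc1ccc(C(C)=O)c(OC)c1C
F2 | step 14 | 5-acetoxy-2-acetyl-3-methoxy-4-methylphenyl trifluoroacetate | CC(=O)Oc1cc(OC(=O)C(F)(F)F)c(C(C)=O)c(OC)c1C
F3 | step 14 | 1-(4,6-dihydroxy-2-methoxy-3-methylphenyl)ethanone | CC(=O)c1c(O)cc(O)c(C)c1OC
F4 | step 14 | 1-{3-[(dimethylamino)methyl]-2,4-dihydroxy-6-methoxy-5-methylphenyl}ethanone | CC(=O)c1c(O)c(CN(C)C)c(O)c(C)c1OC
F5 | step 14 | 1-{3-[(3-acetyl-2,6-dihydroxy-4-methoxy-5-methylphenyl)methyl]-2,4,6-trihydroxyphenyl}butan-1-one | CCCC(=O)c1c(O)cc(O)c(Cc2c(O)c(C)c(OC)c(C(C)=O)c2O)c1O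
F6 | step 14 | 4-butanoyl-3-methoxy-2-methylphenyl acetate | CCCC(=O)c1ccc(OC(C)=O)c(C)c1OC
F7 | step 14 | 5-acetoxy-2-butanoyl-3-methoxy-4-methylphenyl trifluoroacetate | CCCC(=O)c1c(OC(=O)C(F)(F)F)cc(OC(C)=O)c(C)c1OC
F8 | step 14 | 1-(4,6-dihydroxy-2-methoxy-3-methylphenyl)butan-1-one | CCCC(=O)c1c(O)cc(O)c(C)c1OC
F9 | step 14 | 1-{3-[(dimethylamino)methyl]-2,4-dihydroxy-6-methoxy-5-methylphenyl}butan-1-one | CCCC(=O)c1c(O)c(CN(C)C)c(O)c(C)c1OC
F10 | step 12 | 1-{3-[(5-acetyl-2-hydroxy-4-methoxy-3-methylphenyl)methyl]-5-[(dimethylamino)methyl]-2,4,6-trihydroxyphenyl}butan-1-one | CCCC(=O)c1c(O)c(CN(C)C)c(O)c(Cc2cc(C(C)=O)c(OC)c(C)c2O)c1O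
F11 | step 11 | 1-{4-hydroxy-2-methoxy-3-methyl-5-[(2,4,6-trihydroxyphenyl)methyl]phenyl}ethanone | CC(=O)c1cc(Cc2c(O)cc(O)cc2O)c(O)c(C)c1OC
F12 | step 15 | penta(chloroacetate) of 18 | CCCC(=O)c1c(OC(=O)CCl)c(Cc2cc(C(C)=O)c(OC)c(C)c2OC(=O)CCl)c(OC(=O)CCl)c(Cc2cc(C(=O)CCC)c(OC)c(C)c2OC(=O)CCl)c1OC(=O)CCl
F13 | step 15 | penta(chloroacetate) of 18 carrying trifluoroacetoxy groups on A6 and C6 | CCCC(=O)c1c(OC(=O)CCl)c(Cc2c(OC(=O)C(F)(F)F)c(C(C)=O)c(OC)c(C)c2OC(=O)CCl)c(OC(=O)CCl)c(Cc2c(OC(=O)C(F)(F)F)c(C(=O)CCC)c(OC)c(C)c2OC(=O)CCl)c1OC(=O)CCl
F14 | step 15 | Agrimol F penta(chloroacetate) with free hydroxyls on A6 and C6 | CCCC(=O)c1c(OC(=O)CCl)c(Cc2c(O)c(C(C)=O)c(OC)c(C)c2OC(=O)CCl)c(OC(=O)CCl)c(Cc2c(O)c(C(=O)CCC)c(OC)c(C)c2OC(=O)CCl)c1OC(=O)CCl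
A1 | alternative 1 | 4-{[3-acetyl-2,6-bis(benzyloxy)-4-methoxy-5-methylphenyl]methyl}-3-(benzyloxy)cyclobut-2-en-1-one (racemic) | O=C1C=C(OCc2ccccc2)C1Cc1c(OCc2ccccc2)c(C)c(OC)c(C(C)=O)c1OCc1ccccc1
A2 | alternative 1 | {[3-(2,6-bis(benzyloxy)-4-methoxy-3-methylphenyl)prop-1-yn-1-yl]oxy}tri(propan-2-yl)silane | CC(C)[Si](OC#CCc1c(OCc2ccccc2)c(C)c(OC)cc1OCc1ccccc1)(C(C)C)C(C)C
A3 | alternative 1 | 2-{[3-acetyl-2,6-bis(benzyloxy)-4-methoxy-5-methylphenyl]methyl}-3-(benzyloxy)-6-{[2,6-bis(benzyloxy)-4-methoxy-3-methylphenyl]methyl}-5-{[tri(propan-2-yl)silyl]oxy}phenol | Oc1c(Cc2c(OCc3ccccc3)c(C)c(OC)cc2OCc2ccccc2)c(O[Si](C(C)C)(C(C)C)C(C)C)cc(OCc2ccccc2)c1Cc1c(OCc2ccccc2)c(C)c(OC)c(C(C)=O)c1OCc1ccccc1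
A4 | alternative 2 | 5-(benzyloxy)-3-methoxy-4-methyl-2-(trimethylsilyl)phenyl trifluoromethanesulfonate | COc1c(C)c(OCc2ccccc2)cc(OS(=O)(=O)C(F)(F)F)c1[Si](C)(C)C
A5 | alternative 2 | 1-[4-(benzyloxy)-6-hydroxy-2-methoxy-3-methylphenyl]butan-1-one | CCCC(=O)c1c(O)cc(OCc2ccccc2)c(C)c1OC
A6 | alternative 3 | 1-{3-[(3-acetyl-4,6-bis(benzyloxy)-2-oxo-2H-pyran-5-yl)methyl]-2,4,6-tris(benzyloxy)-5-[(4,6-bis(benzyloxy)-3-butanoyl-2-oxo-2H-pyran-5-yl)methyl]phenyl}butan-1-one | CCCC(=O)c1c(OCc2ccccc2)c(CC2=C(OCc3ccccc3)OC(=O)C(C(C)=O)=C2OCc2ccccc2)c(OCc2ccccc2)c(CC2=C(OCc3ccccc3)OC(=O)C(C(=O)CCC)=C2OCc2ccccc2)c1OCc1ccccc1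
A7 | alternative 3 | 1-methoxyprop-1-yne | COC#CC
A8 | alternative 3 | hepta-O-benzyl Agrimol F | CCCC(=O)c1c(OCc2ccccc2)c(Cc2c(OCc3ccccc3)c(C)c(OC)c(C(C)=O)c2OCc2ccccc2)c(OCc2ccccc2)c(Cc2c(OCc3ccccc3)c(C)c(OC)c(C(=O)CCC)c2OCc2ccccc2)c1OCc1ccccc1
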